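**Plan**
- Retrosynthesis: the two prenyl termini are cut back to allyl groups (cross-metathesis) and the 5-OH and 4′-OH to MOM ethers; C4=O and C3–OH are traced to the 3,4-oxirane of an isoflav-3-ene; O1–C2 (Mitsunobu) and C3=C4 (Perkin) are cut to a ring A salicylaldehyde and a ring B arylacetic acid.
- Forward: the ring A aldehyde (allyl placed by Claisen rearrangement) and the ring B acid (allyl placed by directed lithiation) are condensed to a 3-arylcoumarin, which is reduced and re-closed as the 2H-chromene (ring C); oxirane formation, oxidative opening, metathesis and unmasking follow.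
- Feature used: in ring C the tertiary carbinol C3 and the ketone C4 are neighbouring oxidised carbons lying between ring B and ring A, the imprint of oxygen transfer to a C3=C4 olefin conjugated with both aryl rings.
- Stereochemistry: the only stereocentre, C3 (S), comes from catalyst-controlled epoxidation; its C–O bond is never broken afterwards.
- Design choices: allyl stands in for prenyl until after the oxidation so that no second reactive olefin is present, and the 5-OH is carried as a MOM ether rather than a methyl ether so that the end-game needs no Lewis acid.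

Key step: step 12

Assumption: the manganese–salen catalyst is taken to choose the olefin face of the 3-aryl-2H-chromene; the catalyst enantiomer that furnishes the (3S,4R) oxirane is the one used. Isoflavan numbering (O1, C2, C3, C4; ring B primed) is used throughout.

**Step 1**
Reactants: 1 2,4,6-trimethoxybenzaldehyde
Product: 2 2,6-dihydroxy-4-methoxybenzaldehyde
Conditions: AlCl3 (5 equiv), CH2Cl2, 0 °C to reflux; cold 1 M HCl
Reagents that add atoms: none
Why: Chelation-controlled Lewis-acid O-demethylation, in which aluminium bound to the formyl oxygen activates only the two ortho methoxy groups toward chloride attack while the para methoxy group, which cannot chelate, should remain.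

**Step 2**
Reactants: 2 2,6-dihydroxy-4-methoxybenzaldehyde
Product: 3 2-hydroxy-4-methoxy-6-(methoxymethoxy)benzaldehyde
Conditions: MOMCl (1.05 equiv), i-Pr2NEt, CH2Cl2, 0 °C
Reagents that add atoms: chloromethyl methyl ether (MOMCl), COCCl
Why: MOM protection (Williamson-type O-alkylation) of a symmetric diol, which should stop after one hydroxyl because the remaining one is locked in a hydrogen bond to the formyl group and resists the amine base at 0 °C.

**Step 3**
Reactants: 3 2-hydroxy-4-methoxy-6-(methoxymethoxy)benzaldehyde
Product: 4 2-(allyloxy)-4-methoxy-6-(methoxymethoxy)benzaldehyde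
Conditions: allyl bromide, K2CO3, DMF, 50 °C
Reagents that add atoms: allyl bromide, C=CCBr
Why: Williamson etherification of the chelated phenol, which needs carbonate in warm DMF but has no competing nucleophilic site.

**Step 4**
Reactants: 4 2-(allyloxy)-4-methoxy-6-(methoxymethoxy)benzaldehyde
Product: 5 3-allyl-2-hydroxy-4-methoxy-6-(methoxymethoxy)benzaldehyde
Conditions: PhNEt2, 190 °C, argon
Reagents that add atoms: none
Why: Aromatic Claisen rearrangement, in which the allyl group can migrate only to C3, the one free ortho position, so that after tautomerisation it sits between the future O1 and the 7-methoxy group, with the basic solvent protecting the acetal.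

**Step 5**
Reactants: 6 4-hydroxy-2-methoxybenzaldehyde
Product: 7 2-methoxy-4-(methoxymethoxy)benzaldehyde
Conditions: MOMCl, i-Pr2NEt, CH2Cl2, 0 °C to rt
Reagents that add atoms: chloromethyl methyl ether (MOMCl), COCCl
Why: MOM protection of the only phenol, which is acidic through its para formyl group and should react cleanly.

**Step 6**
Reactants: 7 2-methoxy-4-(methoxymethoxy)benzaldehyde
Product: 11 3-allyl-2-methoxy-4-(methoxymethoxy)benzaldehyde, via lithium amino alkoxide 8 (not isolated), via ring-lithiated amino alkoxide 9 (not isolated), via allylated amino alkoxide 10 (not isolated)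
Conditions: N-methylpiperazine, n-BuLi, THF, −20 °C, then 7; n-BuLi, −20 °C; CuBr·SMe2 (cat.), allyl bromide, −78 °C to rt; H2O
Reagents that add atoms: allyl bromide, C=CCBr
Why: Comins in situ protection with directed ortho-lithiation, in which the lithium amide masks the formyl group as an α-amino alkoxide that is inert to butyllithium and only a weak director, so metalation should occur at C3 between the methoxy and MOM-oxy groups, and copper-assisted allylation followed by aqueous collapse of the hemiaminal returns the aldehyde.

**Step 7**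
Reactants: 11 3-allyl-2-methoxy-4-(methoxymethoxy)benzaldehyde
Product: 13 [3-allyl-2-methoxy-4-(methoxymethoxy)phenyl]acetonitrile, via 4-tosyl-2-oxazoline 12 (not isolated)
Conditions: TosMIC, t-BuOK, DME, −50 °C; then MeOH, reflux
Reagents that add atoms: p-toluenesulfonylmethyl isocyanide (TosMIC), Cc1ccc(cc1)S(=O)(=O)C[N+]#[C-]
Why: Van Leusen reductive cyanation, in which the TosMIC anion adds to the aldehyde and closes to the tosyl-oxazoline, which methanol opens with loss of methyl formate and sulfinate to give the one-carbon-homologated nitrile.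

**Step 8**
Reactants: 13 [3-allyl-2-methoxy-4-(methoxymethoxy)phenyl]acetonitrile
Product: 14 [3-allyl-2-methoxy-4-(methoxymethoxy)phenyl]acetic acid
Conditions: KOH, EtOH–H2O, 85 °C; then 1 M HCl to pH 4, 0 °C
Reagents that add atoms: potassium hydroxide, [K+].[OH-]; water, O
Why: Alkaline nitrile hydrolysis, to which the MOM ether is stable and under which the doubly flanked allyl group is not expected to migrate into conjugation in aqueous alcohol below 90 °C, with cold acidification to pH 4 sparing the acetal.

**Step 9**
Reactants: 5 3-allyl-2-hydroxy-4-methoxy-6-(methoxymethoxy)benzaldehyde; 14 [3-allyl-2-methoxy-4-(methoxymethoxy)phenyl]acetic acid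
Product: 15 8-allyl-3-[3-allyl-2-methoxy-4-(methoxymethoxy)phenyl]-7-methoxy-5-(methoxymethoxy)-2H-chromen-2-one
Conditions: Ac2O, Et3N, 115 °C
Reagents that add atoms: none
Why: Perkin–Oglialoro condensation, in which the mixed anhydride of the arylacetic acid condenses with the aldehyde and the ortho phenol lactonises, so C3=C4 and the pyranone ring form in one operation with the buffered basic medium leaving the acetals intact.

**Step 10**
Reactants: 15 8-allyl-3-[3-allyl-2-methoxy-4-(methoxymethoxy)phenyl]-7-methoxy-5-(methoxymethoxy)-2H-chromen-2-one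
Product: 16 (Z)-3-[3-allyl-2-hydroxy-4-methoxy-6-(methoxymethoxy)phenyl]-2-[3-allyl-2-methoxy-4-(methoxymethoxy)phenyl]prop-2-en-1-ol
Conditions: i-Bu2AlH (5 equiv), CH2Cl2, −78 to 0 °C; aq. KNaC4H4O6
Reagents that add atoms: none
Why: 1,2-selective hydride reduction of the lactone, which opens the ring to a phenol and a primary allylic alcohol held cis by the ring-derived Z olefin, while the terminal olefins are not hydroaluminated at this temperature.

**Step 11**
Reactants: 16 (Z)-3-[3-allyl-2-hydroxy-4-methoxy-6-(methoxymethoxy)phenyl]-2-[3-allyl-2-methoxy-4-(methoxymethoxy)phenyl]prop-2-en-1-ol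
Product: 17 8-allyl-3-[3-allyl-2-methoxy-4-(methoxymethoxy)phenyl]-7-methoxy-5-(methoxymethoxy)-2H-chromene
Conditions: PPh3, DIAD, THF, 0 °C
Reagents that add atoms: none
Why: Intramolecular Mitsunobu etherification, in which the phenol (the only acidic OH) displaces the activated primary allylic alcohol in a 6-exo-tet closure, giving the electron-rich 2H-chromene without any acid.

**Step 12**
Reactants: 17 8-allyl-3-[3-allyl-2-methoxy-4-(methoxymethoxy)phenyl]-7-methoxy-5-(methoxymethoxy)-2H-chromene
Product: 18 (3S,4R)-8-allyl-3-[3-allyl-2-methoxy-4-(methoxymethoxy)phenyl]-3,4-epoxy-7-methoxy-5-(methoxymethoxy)chromane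
Conditions: trans-N,N′-bis(3,5-di-tert-butylsalicylidene)-1,2-cyclohexanediaminomanganese chloride [(salen)MnCl of the required handedness, trivalent manganese] (5 mol %), 4-phenylpyridine N-oxide, PhIO, 4 Å molecular sieves, CH2Cl2, −20 °C; cold filtration through basic Al2O3, used at once
Reagents that add atoms: iodosylbenzene, O=Ic1ccccc1
Why: Iodosylbenzene converts the trivalent manganese salen complex into a pentavalent manganese–oxo species, which the electron-rich C3=C4 olefin approaches side-on, forming the C4–O bond first (a benzylic radical stabilised by ring A) and then the C3–O bond. The closest known reaction is the Jacobsen–Katsuki epoxidation of 2H-chromenes and of trisubstituted aryl olefins. The oxirane closes by collapse of the C4-bound oxygen onto C3, a net syn addition of one oxygen atom, so it is necessarily cis-fused to ring C. Both new stereocentres, C3 (S) and C4 (R), are fixed by the olefin face that the C2-symmetric diaminocyclohexane backbone and the tert-butyl groups of the catalyst leave open; C4 follows from C3 through the cis fusion and is erased later. The step needs chemoselectivity for the conjugated olefin and survival of an acid-labile oxirane: the only other olefins are monosubstituted, non-conjugated allyl groups, which the electrophilic oxo species should not touch at this temperature, and the water-free oxidant, the sieves and the cold basic filtration keep the oxirane closed until step 13.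

**Step 13**
Reactants: 18 (3S,4R)-8-allyl-3-[3-allyl-2-methoxy-4-(methoxymethoxy)phenyl]-3,4-epoxy-7-methoxy-5-(methoxymethoxy)chromane
Product: 20 (S)-8-allyl-3-[3-allyl-2-methoxy-4-(methoxymethoxy)phenyl]-3-hydroxy-7-methoxy-5-(methoxymethoxy)chroman-4-one, via C4 alkoxysulfonium ion 19 (not isolated)
Conditions: DMSO–CH2Cl2, pyridinium p-toluenesulfonate (0.1 equiv), 0 °C to rt; then Et3N
Reagents that add atoms: dimethyl sulfoxide, CS(C)=O
Why: Kornblum-type oxidative opening of an epoxide by DMSO, in which mild acid should ionise only the C4–O bond (benzylic to the trioxygenated ring A), DMSO captures the cation and base collapses the alkoxysulfonium ion to the ketone with loss of dimethyl sulfide, so the C3–O bond and its configuration are untouched.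

**Step 14**
Reactants: 20 (S)-8-allyl-3-[3-allyl-2-methoxy-4-(methoxymethoxy)phenyl]-3-hydroxy-7-methoxy-5-(methoxymethoxy)chroman-4-one
Product: 21 (S)-3-hydroxy-7-methoxy-3-[2-methoxy-4-(methoxymethoxy)-3-(3-methylbut-2-enyl)phenyl]-5-(methoxymethoxy)-8-(3-methylbut-2-enyl)chroman-4-one
Conditions: 2-methyl-2-butene–CH2Cl2, RuCl2(=CHPh)(H2IMes)(PCy3) (second-generation Grubbs catalyst, 5 mol %), 40 °C
Reagents that add atoms: 2-methyl-2-butene, CC=C(C)C
Why: Olefin cross-metathesis with a large excess of 2-methyl-2-butene, which should turn both terminal allyl groups into prenyl groups with release of propene, the tertiary alcohol, ketone and acetals being inert to the ruthenium carbene.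

**Step 15**
Reactants: 21 (S)-3-hydroxy-7-methoxy-3-[2-methoxy-4-(methoxymethoxy)-3-(3-methylbut-2-enyl)phenyl]-5-(methoxymethoxy)-8-(3-methylbut-2-enyl)chroman-4-one
Product: 22 sophonorol F
Conditions: HCl (ca. 0.5 M, from AcCl), MeOH–THF, 0 °C to rt
Reagents that add atoms: none
Why: Acid-catalysed acetal exchange (MOM removal) in methanol, helped at O5 by hydrogen bonding to the C4 carbonyl, with dilute acid at or below room temperature chosen to avoid dehydration of the tertiary carbinol and cyclisation of the prenyl groups onto the new phenols.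

**Compound list**
1 | 2,4,6-trimethoxybenzaldehyde | COc1cc(OC)c(C=O)c(OC)c1 | starting material
2 | 2,6-dihydroxy-4-methoxybenzaldehyde | COc1cc(O)c(C=O)c(O)c1 | intermediate
3 | 2-hydroxy-4-methoxy-6-(methoxymethoxy)benzaldehyde | COCOc1cc(OC)cc(O)c1C=O | intermediate
4 | 2-(allyloxy)-4-methoxy-6-(methoxymethoxy)benzaldehyde | C=CCOc1cc(OC)cc(OCOC)c1C=O | intermediate
5 | 3-allyl-2-hydroxy-4-methoxy-6-(methoxymethoxy)benzaldehyde | C=CCc1c(O)c(C=O)c(OCOC)cc1OC | intermediate
6 | 4-hydroxy-2-methoxybenzaldehyde | COc1cc(O)ccc1C=O | starting material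
7 | 2-methoxy-4-(methoxymethoxy)benzaldehyde | COCOc1ccc(C=O)c(OC)c1 | intermediate
8 | lithium α-(4-methylpiperazin-1-yl) alkoxide of 7 (formed in the flask, step 6) | [Li+].[O-]C(N1CCN(C)CC1)c1ccc(OCOC)cc1OC | intermediate
9 | C3-lithiated amino alkoxide (formed in the flask, step 6) | [Li+].[O-]C(N1CCN(C)CC1)c1ccc(OCOC)c([Li])c1OC | intermediate
10 | C3-allylated amino alkoxide (formed in the flask, step 6) | [Li+].[O-]C(N1CCN(C)CC1)c1ccc(OCOC)c(CC=C)c1OC | intermediate
11 | 3-allyl-2-methoxy-4-(methoxymethoxy)benzaldehyde | C=CCc1c(OCOC)ccc(C=O)c1OC | intermediate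
12 | 5-[3-allyl-2-methoxy-4-(methoxymethoxy)phenyl]-4-tosyl-4,5-dihydrooxazole (formed in the flask, step 7) | Cc1ccc(cc1)S(=O)(=O)C1N=COC1c1ccc(OCOC)c(CC=C)c1OC | intermediate
13 | [3-allyl-2-methoxy-4-(methoxymethoxy)phenyl]acetonitrile | N#CCc1ccc(OCOC)c(CC=C)c1OC | intermediate
14 | [3-allyl-2-methoxy-4-(methoxymethoxy)phenyl]acetic acid | OC(=O)Cc1ccc(OCOC)c(CC=C)c1OC | intermediate
15 | 8-allyl-3-[3-allyl-2-methoxy-4-(methoxymethoxy)phenyl]-7-methoxy-5-(methoxymethoxy)-2H-chromen-2-one | O=C1Oc2c(CC=C)c(OC)cc(OCOC)c2C=C1c1ccc(OCOC)c(CC=C)c1OC | intermediate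
16 | (Z)-3-[3-allyl-2-hydroxy-4-methoxy-6-(methoxymethoxy)phenyl]-2-[3-allyl-2-methoxy-4-(methoxymethoxy)phenyl]prop-2-en-1-ol | Oc1c(CC=C)c(OC)cc(OCOC)c1/C=C(\CO)c1ccc(OCOC)c(CC=C)c1OC | intermediate
17 | 8-allyl-3-[3-allyl-2-methoxy-4-(methoxymethoxy)phenyl]-7-methoxy-5-(methoxymethoxy)-2H-chromene | COc1cc(OCOC)c2C=C(c3ccc(OCOC)c(CC=C)c3OC)COc2c1CC=C | intermediate
18 | (3S,4R)-8-allyl-3-[3-allyl-2-methoxy-4-(methoxymethoxy)phenyl]-3,4-epoxy-7-methoxy-5-(methoxymethoxy)chromane | COc1cc(OCOC)c2c(c1CC=C)OC[C@]3(c1ccc(OCOC)c(CC=C)c1OC)O[C@H]23 | intermediate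
19 | (3S)-4-(dimethylsulfoniooxy)-3-hydroxy derivative of the chromane, C4 epimers (formed in the flask, step 13) | COc1cc(OCOC)c2c(c1CC=C)OC[C@@](O)(c1ccc(OCOC)c(CC=C)c1OC)C2O[S+](C)C | intermediate
20 | (S)-8-allyl-3-[3-allyl-2-methoxy-4-(methoxymethoxy)phenyl]-3-hydroxy-7-methoxy-5-(methoxymethoxy)chroman-4-one | COc1cc(OCOC)c2c(c1CC=C)OC[C@@](O)(c1ccc(OCOC)c(CC=C)c1OC)C2=O | intermediate
21 | (S)-3-hydroxy-7-methoxy-3-[2-methoxy-4-(methoxymethoxy)-3-(3-methylbut-2-enyl)phenyl]-5-(methoxymethoxy)-8-(3-methylbut-2-enyl)chroman-4-one | COc1cc(OCOC)c2c(c1CC=C(C)C)OC[C@@](O)(c1ccc(OCOC)c(CC=C(C)C)c1OC)C2=O | intermediate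
22 | sophonorol F, (S)-3,5-dihydroxy-3-[4-hydroxy-2-methoxy-3-(3-methylbut-2-enyl)phenyl]-7-methoxy-8-(3-methylbut-2-enyl)chroman-4-one | COc1cc(O)c2c(c1CC=C(C)C)OC[C@@](O)(c1ccc(O)c(CC=C(C)C)c1OC)C2=O | target

**Step count**
Total: 15 steps. Longest linear sequence: 11 steps (steps 1–4 then 9–15; the ring B branch, steps 5–8 then 9–15, is equally long).

**Steps most likely to fail**

Step 12. The salen complex may discriminate the faces of this trisubstituted olefin poorly, or the oxirane may open on the Lewis-acidic manganese before it can be carried on. The fallback sets out from 17 and returns at 20. Osmium-mediated asymmetric dihydroxylation (OsO4 with the dihydroquinidine-derived ligand (DHQD)2PHAL, CH2Cl2, −78 °C, then aq. NaHSO3) is a known reaction of isoflav-3-enes. With ring B in the aryl-binding quadrant of the Sharpless mnemonic it should add both oxygens to the required face, giving the cis-(3S,4R)-isoflavan-3,4-diol F1. The ligand-accelerated reagent should prefer the electron-rich trisubstituted aryl olefin over the monosubstituted allyl groups when osmium is limiting. IBX in DMSO then oxidises the secondary benzylic hydroxyl of F1 without glycol cleavage to give 20.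

Step 13. Ionisation may occur at C3 instead of C4, ring B may migrate to the C4 cation (semipinacol shift) before DMSO captures it, or a MOM group may be lost to the acid. The fallback sets out from 18 and returns at 20. The oxirane is hydrolysed on purpose in THF–water buffered with NaHCO3, where water alone captures the C4 cation, to give the (3S,4S)-trans-diol F2 together with some of its C4 epimer. The mixture is then oxidised at C4 under Parikh–Doering conditions (SO3·pyridine, DMSO, Et3N) to 20, which removes the C4 centre.

Step 6. Butyllithium may add to the masked formyl group, or the amino alkoxide may steer metalation to C6. The fallback sets out from 7 and returns at 11. The aldehyde is reduced with NaBH4 in MeOH to [2-methoxy-4-(methoxymethoxy)phenyl]methanol F3. Its lithium alkoxide is metalated between the two ether oxygens with n-BuLi–TMEDA and allylated (CuBr·SMe2, allyl bromide) to give [3-allyl-2-methoxy-4-(methoxymethoxy)phenyl]methanol F4. MnO2 in CH2Cl2 then returns the benzylic alcohol F4 to aldehyde 11.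

**Further compounds**
F1 | step 12 | (3S,4R)-8-allyl-3-[3-allyl-2-methoxy-4-(methoxymethoxy)phenyl]-7-methoxy-5-(methoxymethoxy)chromane-3,4-diol (cis) | COc1cc(OCOC)c2c(c1CC=C)OC[C@@](O)(c1ccc(OCOC)c(CC=C)c1OC)[C@@H]2O
F2 | step 13 | (3S,4S)-8-allyl-3-[3-allyl-2-methoxy-4-(methoxymethoxy)phenyl]-7-methoxy-5-(methoxymethoxy)chromane-3,4-diol (trans) | COc1cc(OCOC)c2c(c1CC=C)OC[C@@](O)(c1ccc(OCOC)c(CC=C)c1OC)[C@H]2O
F3 | step 6 | [2-methoxy-4-(methoxymethoxy)phenyl]methanol | COCOc1ccc(CO)c(OC)c1
F4 | step 6 | [3-allyl-2-methoxy-4-(methoxymethoxy)phenyl]methanol | C=CCc1c(OCOC)ccc(CO)c1OC
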